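**Strategy.** The route rests on assembling the pyranone ring of the coumarin from three components. The feature exploited is the benzo-fused edge of that ring: C4a and C8a are neighbouring carbons of an arene made symmetric by its 6,7-oxygenation, C8a bears the ring oxygen O1, and C4 carries only hydrogen. A symmetric aryne and the C=O of a formamide supply exactly this. In one operation 4,5-dimethoxybenzyne inserts into DMF and the resulting ortho-quinone methide is annulated by an α-aryloxyacetate enolate, forming C4a–C4, C8a–O1, C3–C4 and C2–O1. The enolate precursor is the methoxycarbonylmethyl ether of MOM-protected 4-bromoresorcinol; its bromine marks the later propanoate chain.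

Key step: step 3

Remark 1: the target has no stereocentre and no stereogenic double bond, so it is achiral and no step needs stereocontrol.

Remark 2: the resorcinol phenol is protected as a MOM acetal and not as a benzyl ether, because a benzyl aryl ether is at least as open to thiolate SN2 attack as the 7-OMe that step 4 must cleave. The acetal also comes off in acidic methanol, where the open hydroxy methyl ester is favoured over the dihydrocoumarin.

Step 1
Reactants: 1 4-bromoresorcinol; 2 methyl bromoacetate
Product: 3 methyl 2-(4-bromo-3-hydroxyphenoxy)acetate
Conditions: K2CO3 (1.0 equiv), 2 (1.0 equiv, slow addition), acetone, 0 °C → rt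
Reagents that add atoms: none
Why: Williamson ether synthesis in which, with one equivalent each of base and electrophile, the oxygen para to bromine (less shielded, more nucleophilic phenoxide) should be alkylated in preference to the oxygen flanked by the ortho bromine, with bis-ether and regioisomer removed by chromatography.

Step 2
Reactants: 3 methyl 2-(4-bromo-3-hydroxyphenoxy)acetate
Product: 4 methyl 2-[4-bromo-3-(methoxymethoxy)phenoxy]acetate
Conditions: MOMCl, i-Pr2NEt, CH2Cl2, 0 °C → rt
Reagents that add atoms: chloromethyl methyl ether (MOMCl), COCCl
Why: O-alkylation of the remaining phenol with an α-chloro ether (MOM protection) under amine base, which leaves the methyl ester and aryl bromide untouched and gives an acetal that resists the enolate, fluoride, thiolate and palladium conditions that follow.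

Step 3
Reactants: 5 4,5-dimethoxy-2-(trimethylsilyl)phenyl trifluoromethanesulfonate; 6 N,N-dimethylformamide; 4 methyl 2-[4-bromo-3-(methoxymethoxy)phenoxy]acetate
Product: 11 3-[4-bromo-3-(methoxymethoxy)phenoxy]-6,7-dimethoxy-2H-chromen-2-one, via 4,5-dimethoxybenzyne 7 (not isolated), via ortho-quinone methide 8 (not isolated), via lithium enolate 9 (not isolated), via aminodihydrocoumarin 10 (not isolated)
Conditions: i) 5 (1.5 equiv), anhydrous CsF (3 equiv), DMF (6, solvent), rt, until 5 is consumed; ii) added to 9 [4, LiHMDS (1.1 equiv), THF, −78 °C], −78 °C → rt; iii) AcOH, rt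
Reagents that add atoms: none
Why: Proposed new method: fluoride-induced desilylation of 5 with loss of triflate gives the aryne 7, which the carbonyl oxygen of the solvent DMF attacks; the aryl anion closes onto the iminium carbon to a benzoxete (C8a–O1 and C4a–C4 formed) that opens to the ortho-quinone methide 8, and the enolate 9 should add to its aminomethylene carbon (C3–C4). The liberated phenoxide then closes the pyranone by 6-exo-trig attack on the methyl ester (C2–O1, giving 10), and loss of dimethylamine from the benzylic C4, eased by the para 7-methoxy group and the acidic C3–H, installs C3=C4 of 11. The closest known reaction type is the three-component coupling of arynes, DMF and active-methylene enolates (malonates, β-keto esters) to coumarins; an α-aryloxy monoester enolate has not been used in it, but it is a stronger nucleophile than those and keeps the single α-hydrogen that the final elimination needs. No stereocentre is formed, and the geometries drawn for 8 and 9 are lost in the aromatic product. Regiochemistry needs no control because the two aryne carbons of 7 are equivalent, so either sense of insertion gives the same 6,7-dimethoxy pattern. The selectivity that does matter, capture of 7 by DMF and not by the enolate or hexamethyldisilazane, is secured by completing aryne generation in neat DMF before the cold enolate is met, while the aryl bromide, acetal and ester of 4 are inert to fluoride and to LiHMDS at −78 °C.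

Step 4
Reactants: 11 3-[4-bromo-3-(methoxymethoxy)phenoxy]-6,7-dimethoxy-2H-chromen-2-one
Product: 12 3-[4-bromo-3-(methoxymethoxy)phenoxy]-7-hydroxy-6-methoxy-2H-chromen-2-one
Conditions: NaSEt (3 equiv), degassed DMF, 90 °C; aq. NH4Cl work-up
Reagents that add atoms: none
Why: Nucleophilic (SN2) O-demethylation by thiolate, which should select the 7-OMe because O7 is para to C4a and thus conjugated through C4=C3 with the lactone carbonyl, making its phenoxide a far better leaving group than that of O6; the 7-phenoxide once formed deactivates the ring against a second cleavage, the acetal, aryl bromide and diaryl ether offer no comparably activated site, and reversible thiolate addition to the lactone is undone on work-up.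

Step 5
Reactants: 12 3-[4-bromo-3-(methoxymethoxy)phenoxy]-7-hydroxy-6-methoxy-2H-chromen-2-one; 13 methyl acrylate
Product: 14 methyl (2E)-3-{4-[(7-hydroxy-6-methoxy-2-oxo-2H-chromen-3-yl)oxy]-2-(methoxymethoxy)phenyl}prop-2-enoate
Conditions: Pd(OAc)2 (5 mol%), P(o-tol)3 (10 mol%), Et3N, DMF, 100 °C
Reagents that add atoms: none
Why: Mizoroki–Heck reaction in which oxidative addition of the electron-rich aryl bromide, syn-insertion of the acrylate and syn-β-hydride elimination should give the E-cinnamate, while the free 7-hydroxyl, the lactone and the acetal tolerate the amine base.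

Step 6
Reactants: 14 methyl (2E)-3-{4-[(7-hydroxy-6-methoxy-2-oxo-2H-chromen-3-yl)oxy]-2-(methoxymethoxy)phenyl}prop-2-enoate
Product: 16 methyl 3-{2-hydroxy-4-[(7-hydroxy-6-methoxy-2-oxo-2H-chromen-3-yl)oxy]phenyl}propanoate, via saturated MOM ether 15 (not isolated)
Conditions: H2 (1 atm), 10% Pd/C, MeOH–EtOAc, rt, stopped at one equivalent of H2; filter; then 1.25 M HCl in MeOH, rt → 40 °C; solid NaHCO3 before concentration
Reagents that add atoms: none
Why: Catalytic hydrogenation should saturate the disubstituted cinnamate alkene well before the trisubstituted, oxygen-bearing C3=C4 of the coumarin, and the following acid-catalysed acetal exchange with methanol removes the MOM group in a medium where the open hydroxy methyl ester is favoured over lactonisation, provided the acid is neutralised before the solvent is removed.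

**Compound list**

1 | 4-bromoresorcinol (4-bromobenzene-1,3-diol) | Oc1ccc(Br)c(O)c1 | starting material
2 | methyl bromoacetate | COC(=O)CBr | starting material
3 | methyl 2-(4-bromo-3-hydroxyphenoxy)acetate | COC(=O)COc1ccc(Br)c(O)c1 | intermediate
4 | methyl 2-[4-bromo-3-(methoxymethoxy)phenoxy]acetate | COC(=O)COc1ccc(Br)c(OCOC)c1 | intermediate
5 | 4,5-dimethoxy-2-(trimethylsilyl)phenyl trifluoromethanesulfonate | COc1cc(OS(=O)(=O)C(F)(F)F)c(cc1OC)[Si](C)(C)C | starting material
6 | N,N-dimethylformamide | CN(C)C=O | starting material
7 | 4,5-dimethoxybenzyne (1,2-didehydro-4,5-dimethoxybenzene) | COC1=CC#CC=C1OC | intermediate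
8 | (6E)-6-[(dimethylamino)methylidene]-3,4-dimethoxycyclohexa-2,4-dien-1-one (ortho-quinone methide; same species as the 2-[(dimethyliminio)methyl]-4,5-dimethoxyphenolate zwitterion, so the drawn geometry is labile) | CN(C)/C=C1\C=C(OC)C(OC)=CC1=O | intermediate
9 | lithium 2-[4-bromo-3-(methoxymethoxy)phenoxy]-1-methoxyethen-1-olate (enolate of 4, drawn with O–Li cis to the aryloxy oxygen) | [Li+].[O-]/C(OC)=C\Oc1ccc(Br)c(OCOC)c1 | intermediate
10 | 3-[4-bromo-3-(methoxymethoxy)phenoxy]-4-(dimethylamino)-6,7-dimethoxy-3,4-dihydro-2H-chromen-2-one (racemic mixture of diastereomers, both centres lost on elimination) | COc1cc2c(cc1OC)OC(=O)C(Oc1ccc(Br)c(OCOC)c1)C2N(C)C | intermediate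
11 | 3-[4-bromo-3-(methoxymethoxy)phenoxy]-6,7-dimethoxy-2H-chromen-2-one | COc1cc2cc(Oc3ccc(Br)c(OCOC)c3)c(=O)oc2cc1OC | intermediate
12 | 3-[4-bromo-3-(methoxymethoxy)phenoxy]-7-hydroxy-6-methoxy-2H-chromen-2-one | COc1cc2cc(Oc3ccc(Br)c(OCOC)c3)c(=O)oc2cc1O | intermediate
13 | methyl acrylate | C=CC(=O)OC | starting material
14 | methyl (2E)-3-{4-[(7-hydroxy-6-methoxy-2-oxo-2H-chromen-3-yl)oxy]-2-(methoxymethoxy)phenyl}prop-2-enoate | COC(=O)/C=C/c1ccc(Oc2cc3cc(OC)c(O)cc3oc2=O)cc1OCOC | intermediate
15 | methyl 3-{4-[(7-hydroxy-6-methoxy-2-oxo-2H-chromen-3-yl)oxy]-2-(methoxymethoxy)phenyl}propanoate | COC(=O)CCc1ccc(Oc2cc3cc(OC)c(O)cc3oc2=O)cc1OCOC | intermediate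
16 | methyl 3-{2-hydroxy-4-[(7-hydroxy-6-methoxy-2-oxo-2H-chromen-3-yl)oxy]phenyl}propanoate (achiral) | COC(=O)CCc1ccc(Oc2cc3cc(OC)c(O)cc3oc2=O)cc1O | target

**Totals.** Total step count: 6. Longest linear sequence: 6 steps (1 → 3 → 4 → 11 → 12 → 14 → 16).

**Steps most likely to fail**

Step 3 (proposed new method). The aryne may be intercepted by the enolate or by hexamethyldisilazane if desilylation is still running when the enolate arrives. The aryne–DMF adduct may decay before it is trapped, the enolate may self-condense on warming, or the sequence may stall at the amine adduct without elimination. The fallback uses known chemistry and sets out from 4. Saponification (LiOH, THF–H2O) gives 2-[4-bromo-3-(methoxymethoxy)phenoxy]acetic acid F1. Perkin-type condensation of this acid with commercial 2-hydroxy-4,5-dimethoxybenzaldehyde (Ac2O, Et3N, 110 °C) acylates the salicylaldehyde oxygen and closes the pyranone by intramolecular aldol condensation and dehydration. It comes back to the route at 11.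

Step 4. Site selectivity between the two methyl ethers may be lost, demethylation may go too far, or thiolate may attack the acetal carbon or open the lactone irreversibly. The fallback differentiates O6 and O7 in the building block and sets out from 4. The acid F1, made as in the fallback to step 3, is condensed under the same Perkin conditions with commercial 2,4-dihydroxy-5-methoxybenzaldehyde, whose para hydroxyl is acetylated in the same pot. This gives 3-[4-bromo-3-(methoxymethoxy)phenoxy]-6-methoxy-2-oxo-2H-chromen-7-yl acetate F2. Mild methanolysis of the aryl acetate (K2CO3, MeOH, 0 °C) comes back to the route at 12.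

Step 1. Alkylation may occur at the wrong phenolic oxygen or twice. The fallback sets out from methyl bromoacetate 2 and uses commercial resorcinol monobenzoate (3-hydroxyphenyl benzoate) in place of 1. Williamson alkylation (K2CO3, acetone) gives methyl 2-[3-(benzoyloxy)phenoxy]acetate F3, in which the alkoxy group is the only strong para director. Bromination with NBS in MeCN should therefore occur para to it and ortho to the deactivating ester oxygen, giving methyl 2-[3-(benzoyloxy)-4-bromophenoxy]acetate F4. Methanolysis of the aryl benzoate (K2CO3, MeOH, rt) comes back to the route at 3.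

**Further compounds**

F1 | step 3 | 2-[4-bromo-3-(methoxymethoxy)phenoxy]acetic acid | OC(=O)COc1ccc(Br)c(OCOC)c1
F2 | step 4 | 3-[4-bromo-3-(methoxymethoxy)phenoxy]-6-methoxy-2-oxo-2H-chromen-7-yl acetate | COc1cc2cc(Oc3ccc(Br)c(OCOC)c3)c(=O)oc2cc1OC(C)=O
F3 | step 1 | methyl 2-[3-(benzoyloxy)phenoxy]acetate | COC(=O)COc1cccc(OC(=O)c2ccccc2)c1
F4 | step 1 | methyl 2-[3-(benzoyloxy)-4-bromophenoxy]acetate | COC(=O)COc1ccc(Br)c(OC(=O)c2ccccc2)c1
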